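**Plan**
- Retrosynthesis: the six O–Me bonds and the formyl group (from a nitrile) are cut first, then C1–H/C11b–H (furan reduction), the C7–(4-methoxyphenyl) bond (Friedel–Crafts), the C6–aryl bond (ketone α-arylation), then C11b–C11c and O2–C2a together, and last C6–C7 (benzylzinc plus aldehyde) and the anisyl ketone C–C bond.
- Enabling feature: furan carbon C11b and furan oxygen O2 sit on adjacent carbons (C11c, C2a) of ring A (the resorcinol ring fused to the furan), which is the pattern left when a ketone enolate C-arylates and then O-arylates a 1-iodo-2-bromoarene.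
- Forward: a ring-A benzyl bromide and a ring-B aldehyde ester are joined (C6–C7) and the anisyl ketone is installed. The tandem arylation then closes the seven-membered ring and, after it, the furan. C7 passes through this step as a silyl ether, because a carbonyl at C6 or C7 would divert the enolate into aldol or wrong-side O-arylation.
- After the key step: C7 ketone, α-arylation at C6, reduction, anisylation at C7, furan reduction, nitrile to aldehyde, demethylation.
- Stereochemistry: C6 by Ru transfer hydrogenation with dynamic kinetic resolution of the α-aryl ketone; C7 by anti attack of anisole on the ring-B-stabilised cation; C11b by protonation anti to the C6 aryl group; C1 by acid equilibration to the 1,11b-trans isomer.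

Key step: step 10

Remark: locants follow benzo[6,7]cyclohepta[1,2,3-cd]benzofuran (C1 = aryl-bearing furan carbon, O2, C6 = bridge carbon on ring A, C7 = bridge carbon on ring B, C11b = furan carbon bonded to ring B, ring A = C2a–C5a/C11c, ring B = C7a–C11a); the (S,S)-Ru catalyst is assumed to act cis-selectively with the facial sense known for 1-tetralone, otherwise its enantiomer is used.

Step 1
Reactants: 1 methyl 2-(3,5-dimethoxyphenyl)acetate
Product: 2 methyl 2-(2-formyl-3,5-dimethoxyphenyl)acetate
Conditions: POCl3, DMF, 0 → 60 °C; then H2O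
Reagents that add atoms: N,N-dimethylformamide CN(C)C=O; water O
Why: Vilsmeier–Haack formylation of the electron-rich ring should occur ortho to the side chain and para to a methoxy group (the site between the two methoxy groups is more hindered), and the ester is inert to the chloroiminium reagent.

Step 2
Reactants: 3 2-amino-5-methoxybenzoic acid
Product: 4 2-amino-3-bromo-5-methoxybenzoic acid
Conditions: NBS, DMF, 0 °C → rt
Reagents that add atoms: N-bromosuccinimide O=C1CCC(=O)N1Br
Why: Electrophilic aromatic bromination is steered by the amino group to its only free ortho position (its para position carries the methoxy group), which gives the contiguous substitution pattern needed for ring A.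

Step 3
Reactants: 4 2-amino-3-bromo-5-methoxybenzoic acid
Product: 6 3-bromo-2-iodo-5-methoxybenzoic acid, via arenediazonium chloride 5 (not isolated)
Conditions: NaNO2, aq. HCl, 0 °C; then KI, 0 → 50 °C
Reagents that add atoms: potassium iodide [K+].[I-]
Why: Diazotisation followed by iodide displacement (Sandmeyer-type iodination, no copper needed) puts iodine on the carbon between the carboxyl and bromo groups, as in the classical route from anthranilic acids to 2-iodobenzoic acids.

Step 4
Reactants: 6 3-bromo-2-iodo-5-methoxybenzoic acid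
Product: 7 (3-bromo-2-iodo-5-methoxyphenyl)methanol
Conditions: BH3·THF, THF, 0 °C → rt; then H2O
Reagents that add atoms: none
Why: Borane reduction of a carboxylic acid proceeds through the acyloxyborane and is chemoselective, leaving both aryl halides untouched.

Step 5
Reactants: 7 (3-bromo-2-iodo-5-methoxyphenyl)methanol
Product: 8 1-bromo-3-(bromomethyl)-2-iodo-5-methoxybenzene
Conditions: PBr3, CH2Cl2, 0 °C
Reagents that add atoms: phosphorus tribromide BrP(Br)Br
Why: Bromination of the primary benzylic alcohol through its phosphite ester (SN2 by bromide) is standard and does not affect the aryl halides or the ether.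

Step 6
Reactants: 8 1-bromo-3-(bromomethyl)-2-iodo-5-methoxybenzene; 2 methyl 2-(2-formyl-3,5-dimethoxyphenyl)acetate
Product: 11 1-[(3-bromo-2-iodo-5-methoxyphenyl)methyl]-6,8-dimethoxyisochroman-3-one (racemic), via benzylzinc bromide 9 (not isolated), via hydroxy ester 10 (not isolated)
Conditions: Zn dust, LiCl, THF, 0 °C; then 2, 0 → 40 °C; then H2O
Reagents that add atoms: none
Why: Zinc inserts into the benzylic C–Br bond far faster than into the aryl halides, the benzylzinc reagent adds to the aldehyde but not to the ester (Barbier-/Reformatsky-type 1,2-addition), and the zinc alkoxide closes the six-membered lactone; the carbinol centre forms racemic (it is oxidised in step 12) and any uncyclised hydroxy ester gives the same amide in step 7.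

Step 7
Reactants: 11 1-[(3-bromo-2-iodo-5-methoxyphenyl)methyl]-6,8-dimethoxyisochroman-3-one
Product: 12 2-{2-[2-(3-bromo-2-iodo-5-methoxyphenyl)-1-hydroxyethyl]-3,5-dimethoxyphenyl}-N-methoxy-N-methylacetamide (racemic)
Conditions: MeNHOMe·HCl (slight excess), iPrMgCl, THF, −20 °C; then 11, −20 → 0 °C; then H2O
Reagents that add atoms: N,O-dimethylhydroxylamine hydrochloride CNOC.Cl
Why: Weinreb aminolysis of the lactone by the pre-formed chloromagnesium amide opens the ring to the hydroxy amide, and no free Grignard reagent remains to exchange with the aryl iodide.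

Step 8
Reactants: 12 2-{2-[2-(3-bromo-2-iodo-5-methoxyphenyl)-1-hydroxyethyl]-3,5-dimethoxyphenyl}-N-methoxy-N-methylacetamide
Product: 13 2-{2-[2-(3-bromo-2-iodo-5-methoxyphenyl)-1-(tert-butyldimethylsilyloxy)ethyl]-3,5-dimethoxyphenyl}-N-methoxy-N-methylacetamide (racemic)
Conditions: TBSOTf, 2,6-lutidine, CH2Cl2, −78 → 0 °C
Reagents that add atoms: tert-butyldimethylsilyl trifluoromethanesulfonate CC(C)(C)[Si](C)(C)OS(=O)(=O)C(F)(F)F
Why: Silyl triflate protection of the hindered benzylic alcohol prevents relactonisation, lactol formation with the coming ketone, and Pd-catalysed O-arylation of the alkoxide in step 10.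

Step 9
Reactants: 13 2-{2-[2-(3-bromo-2-iodo-5-methoxyphenyl)-1-(tert-butyldimethylsilyloxy)ethyl]-3,5-dimethoxyphenyl}-N-methoxy-N-methylacetamide; 14 4-methoxyphenylmagnesium bromide
Product: 15 2-{2-[2-(3-bromo-2-iodo-5-methoxyphenyl)-1-(tert-butyldimethylsilyloxy)ethyl]-3,5-dimethoxyphenyl}-1-(4-methoxyphenyl)ethan-1-one (racemic)
Conditions: 14 (1.5 equiv), THF, −20 → 0 °C; then H2O
Reagents that add atoms: none
Why: Weinreb ketone synthesis: the chelated tetrahedral adduct stops at the ketone stage, and an aryl Grignard reagent at or below 0 °C should not exchange with the aryl iodide.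

Step 10
Reactants: 15 2-{2-[2-(3-bromo-2-iodo-5-methoxyphenyl)-1-(tert-butyldimethylsilyloxy)ethyl]-3,5-dimethoxyphenyl}-1-(4-methoxyphenyl)ethan-1-one
Product: 17 tert-butyl{[4,8,10-trimethoxy-1-(4-methoxyphenyl)-6,7-dihydrobenzo[6,7]cyclohepta[1,2,3-cd]benzofuran-7-yl]oxy}dimethylsilane (racemic), via seven-membered bromo ketone 16 (not isolated)
Conditions: Pd2(dba)3 (5 mol %), DPEphos (12 mol %), Cs2CO3 (3 equiv), toluene (0.01 M), 110 °C
Reagents that add atoms: none
Why: Pd(0) inserts into the C–I bond (faster than C–Br), the caesium enolate of the benzyl aryl ketone binds palladium and C–C reductive elimination (ketone α-arylation) closes the seven-membered ring; the resulting α,α-diaryl ketone is more acidic, its enolate captures palladium after insertion into the neighbouring C–Br bond, and C–O reductive elimination (enolate O-arylation) closes the furan. The closest known reaction type is the Pd-catalysed tandem C-/O-arylation of benzyl aryl ketones with 1,2-dihaloarenes to 2,3-diarylbenzofurans, combined with intramolecular ketone α-arylation to benzo-fused seven-membered rings. The seven-membered ring closes by intramolecular α-arylation through an eight-membered palladacycle, and the furan closes by five-membered C–O reductive elimination from the O-bound palladium enolate at the adjacent carbon. No stereocentre is created; the enolate carbon becomes sp2, and C7 stays racemic until it is oxidised. The step needs iodide-before-bromide and carbon-before-oxygen selectivity: the first follows from oxidative-addition rates and the second from ring size (O-attack at the iodide site would need a nine-membered ring), while the silyl ether leaves the anisyl ketone as the only enolisable carbonyl and removes the hydroxyl that would O-arylate, and high dilution suppresses intermolecular coupling.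

Step 11
Reactants: 17 tert-butyl{[4,8,10-trimethoxy-1-(4-methoxyphenyl)-6,7-dihydrobenzo[6,7]cyclohepta[1,2,3-cd]benzofuran-7-yl]oxy}dimethylsilane
Product: 18 4,8,10-trimethoxy-1-(4-methoxyphenyl)-6,7-dihydrobenzo[6,7]cyclohepta[1,2,3-cd]benzofuran-7-ol (racemic)
Conditions: TBAF, THF, 0 °C → rt
Reagents that add atoms: none
Why: Fluoride-induced desilylation (Si–F bond formation) frees the benzylic alcohol under non-acidic conditions that cannot ionise this electron-rich carbinol.

Step 12
Reactants: 18 4,8,10-trimethoxy-1-(4-methoxyphenyl)-6,7-dihydrobenzo[6,7]cyclohepta[1,2,3-cd]benzofuran-7-ol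
Product: 19 4,8,10-trimethoxy-1-(4-methoxyphenyl)benzo[6,7]cyclohepta[1,2,3-cd]benzofuran-7(6H)-one
Conditions: MnO2 (activated, excess), CH2Cl2, rt
Reagents that add atoms: none
Why: Activated manganese dioxide oxidises the electron-rich benzylic alcohol to the aryl ketone under neutral heterogeneous conditions and should not touch the benzofuran.

Step 13
Reactants: 19 4,8,10-trimethoxy-1-(4-methoxyphenyl)benzo[6,7]cyclohepta[1,2,3-cd]benzofuran-7(6H)-one; 20 3-bromo-4-methoxybenzonitrile
Product: 21 4-methoxy-3-[4,8,10-trimethoxy-1-(4-methoxyphenyl)-7-oxo-6,7-dihydrobenzo[6,7]cyclohepta[1,2,3-cd]benzofuran-6-yl]benzonitrile (racemic)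
Conditions: Pd(OAc)2 (5 mol %), XPhos (10 mol %), NaOtBu (2.2 equiv), toluene, 80 °C; then H2O
Reagents that add atoms: none
Why: Pd-catalysed ketone α-arylation (Buchwald–Hartwig type) at the only enolisable position, the benzylic C6 methylene; the product is held as its hindered enolate, which stops the reaction at monoarylation, and C6 forms racemic and configurationally labile.

Step 14
Reactants: 21 4-methoxy-3-[4,8,10-trimethoxy-1-(4-methoxyphenyl)-7-oxo-6,7-dihydrobenzo[6,7]cyclohepta[1,2,3-cd]benzofuran-6-yl]benzonitrile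
Product: 22 3-[(6R,7S)-7-hydroxy-4,8,10-trimethoxy-1-(4-methoxyphenyl)-6,7-dihydrobenzo[6,7]cyclohepta[1,2,3-cd]benzofuran-6-yl]-4-methoxybenzonitrile (6,7-cis)
Conditions: RuCl[(S,S)-TsDPEN](p-cymene) (3 mol %), HCO2H/Et3N (1:1.2), DMF, 40 °C
Reagents that add atoms: none
Why: Noyori–Ikariya asymmetric transfer hydrogenation with dynamic kinetic resolution: the doubly benzylic C6–H epimerises fast in the amine-rich medium, and the (S,S)-catalyst should reduce one ketone enantiomer on the face anti to the C6 aryl group, setting C7 (S) by catalyst control and C6 (R) through the cis preference known for 2-aryl benzo-fused cyclic ketones; the excess amine keeps the acid-labile carbinol from ionising.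

Step 15
Reactants: 22 3-[(6R,7S)-7-hydroxy-4,8,10-trimethoxy-1-(4-methoxyphenyl)-6,7-dihydrobenzo[6,7]cyclohepta[1,2,3-cd]benzofuran-6-yl]-4-methoxybenzonitrile; 23 anisole
Product: 24 4-methoxy-3-[(6R,7S)-4,8,10-trimethoxy-1,7-bis(4-methoxyphenyl)-6,7-dihydrobenzo[6,7]cyclohepta[1,2,3-cd]benzofuran-6-yl]benzonitrile (6,7-trans diaryl)
Conditions: 23 (20 equiv), TfOH (10 mol %), CH2Cl2, −40 → 0 °C
Reagents that add atoms: none
Why: Friedel–Crafts alkylation through the C7 benzylic cation, which is stabilised by the ortho and para methoxy groups of ring B; anisole should attack through its para position on the face opposite the neighbouring C6 aryl group, so C7 is set trans to it by the fixed C6 centre (the former carbinol configuration is irrelevant), and low temperature with excess anisole favours capture over loss of the C6 proton.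

Step 16
Reactants: 24 4-methoxy-3-[(6R,7S)-4,8,10-trimethoxy-1,7-bis(4-methoxyphenyl)-6,7-dihydrobenzo[6,7]cyclohepta[1,2,3-cd]benzofuran-6-yl]benzonitrile
Product: 25 4-methoxy-3-[(1S,6R,7S,11bS)-4,8,10-trimethoxy-1,7-bis(4-methoxyphenyl)-1,6,7,11b-tetrahydrobenzo[6,7]cyclohepta[1,2,3-cd]benzofuran-6-yl]benzonitrile
Conditions: Et3SiH (4 equiv), TFA/CH2Cl2 (1:2), 0 °C → rt
Reagents that add atoms: none
Why: Ionic hydrogenation of the benzofuran (protonation, then silane hydride transfer): C11b should be protonated on the face away from the pseudo-axial C6 aryl group on the neighbouring peri carbon, which sets C11b, hydride then reduces the C1 oxocarbenium ion stabilised by O2 and the anisyl group, and reversible ionisation of the C1–O2 benzylic ether bond in TFA lets C1 settle as the more stable 1,11b-trans isomer; nitrile, methyl ethers and the tetraarylethane unit are inert.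

Step 17
Reactants: 25 4-methoxy-3-[(1S,6R,7S,11bS)-4,8,10-trimethoxy-1,7-bis(4-methoxyphenyl)-1,6,7,11b-tetrahydrobenzo[6,7]cyclohepta[1,2,3-cd]benzofuran-6-yl]benzonitrile
Product: 27 4-methoxy-3-[(1S,6R,7S,11bS)-4,8,10-trimethoxy-1,7-bis(4-methoxyphenyl)-1,6,7,11b-tetrahydrobenzo[6,7]cyclohepta[1,2,3-cd]benzofuran-6-yl]benzaldehyde, via N-aluminated aldimine 26 (not isolated)
Conditions: DIBAL-H (1.5 equiv), CH2Cl2, −78 °C; then 1 M HCl, 0 °C
Reagents that add atoms: water O
Why: DIBAL-H adds one hydride to the nitrile to give an N-aluminated aldimine that is stable at low temperature and is hydrolysed to the aldehyde on acidic work-up; no other reducible group is present.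

Step 18
Reactants: 27 4-methoxy-3-[(1S,6R,7S,11bS)-4,8,10-trimethoxy-1,7-bis(4-methoxyphenyl)-1,6,7,11b-tetrahydrobenzo[6,7]cyclohepta[1,2,3-cd]benzofuran-6-yl]benzaldehyde
Product: 28 vitisinol B, 3-[(1S,6R,7S,11bS)-4,8,10-trihydroxy-1,7-bis(4-hydroxyphenyl)-1,6,7,11b-tetrahydrobenzo[6,7]cyclohepta[1,2,3-cd]benzofuran-6-yl]-4-hydroxybenzaldehyde
Conditions: BBr3 (12 equiv), CH2Cl2, −78 °C → rt; then ice/H2O
Reagents that add atoms: none
Why: Boron tribromide cleaves all six aryl methyl ethers by Lewis acid activation and bromide attack at methyl; the aldehyde should survive, the C6, C7 and C11b centres are not ionisable, and C1, the only centre that could open under the Lewis acid, is already in its thermodynamically preferred trans arrangement.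

**Compound list**
1 | methyl 2-(3,5-dimethoxyphenyl)acetate | COC(=O)Cc1cc(OC)cc(OC)c1 | starting material
2 | methyl 2-(2-formyl-3,5-dimethoxyphenyl)acetate | COC(=O)Cc1cc(OC)cc(OC)c1C=O | intermediate
3 | 2-amino-5-methoxybenzoic acid | COc1ccc(N)c(c1)C(=O)O | starting material
4 | 2-amino-3-bromo-5-methoxybenzoic acid | COc1cc(Br)c(N)c(c1)C(=O)O | intermediate
5 | 2-bromo-6-carboxy-4-methoxybenzenediazonium chloride | COc1cc(Br)c([N+]#N)c(c1)C(=O)O.[Cl-] | intermediate
6 | 3-bromo-2-iodo-5-methoxybenzoic acid | COc1cc(Br)c(I)c(c1)C(=O)O | intermediate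
7 | (3-bromo-2-iodo-5-methoxyphenyl)methanol | COc1cc(Br)c(I)c(CO)c1 | intermediate
8 | 1-bromo-3-(bromomethyl)-2-iodo-5-methoxybenzene | COc1cc(Br)c(I)c(CBr)c1 | intermediate
9 | (3-bromo-2-iodo-5-methoxybenzyl)zinc bromide | COc1cc(Br)c(I)c(C[Zn]Br)c1 | intermediate
10 | methyl 2-{2-[2-(3-bromo-2-iodo-5-methoxyphenyl)-1-hydroxyethyl]-3,5-dimethoxyphenyl}acetate (racemic; present as its zinc alkoxide) | COC(=O)Cc1cc(OC)cc(OC)c1C(O)Cc1cc(OC)cc(Br)c1I | intermediate
11 | 1-[(3-bromo-2-iodo-5-methoxyphenyl)methyl]-6,8-dimethoxyisochroman-3-one (racemic) | COc1cc2CC(=O)OC(Cc3cc(OC)cc(Br)c3I)c2c(OC)c1 | intermediate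
12 | 2-{2-[2-(3-bromo-2-iodo-5-methoxyphenyl)-1-hydroxyethyl]-3,5-dimethoxyphenyl}-N-methoxy-N-methylacetamide (racemic) | CON(C)C(=O)Cc1cc(OC)cc(OC)c1C(O)Cc1cc(OC)cc(Br)c1I | intermediate
13 | 2-{2-[2-(3-bromo-2-iodo-5-methoxyphenyl)-1-(tert-butyldimethylsilyloxy)ethyl]-3,5-dimethoxyphenyl}-N-methoxy-N-methylacetamide (racemic) | CON(C)C(=O)Cc1cc(OC)cc(OC)c1C(O[Si](C)(C)C(C)(C)C)Cc1cc(OC)cc(Br)c1I | intermediate
14 | 4-methoxyphenylmagnesium bromide | COc1ccc([Mg]Br)cc1 | starting material
15 | 2-{2-[2-(3-bromo-2-iodo-5-methoxyphenyl)-1-(tert-butyldimethylsilyloxy)ethyl]-3,5-dimethoxyphenyl}-1-(4-methoxyphenyl)ethan-1-one (racemic; key-step precursor) | COc1ccc(cc1)C(=O)Cc1cc(OC)cc(OC)c1C(O[Si](C)(C)C(C)(C)C)Cc1cc(OC)cc(Br)c1I | intermediate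
16 | [4-bromo-10-(tert-butyldimethylsilyloxy)-2,7,9-trimethoxy-10,11-dihydro-5H-dibenzo[a,d][7]annulen-5-yl](4-methoxyphenyl)methanone (diastereomer mixture) | COc1ccc(cc1)C(=O)C1c2cc(OC)cc(OC)c2C(O[Si](C)(C)C(C)(C)C)Cc2cc(OC)cc(Br)c12 | intermediate
17 | tert-butyl{[4,8,10-trimethoxy-1-(4-methoxyphenyl)-6,7-dihydrobenzo[6,7]cyclohepta[1,2,3-cd]benzofuran-7-yl]oxy}dimethylsilane (racemic; key-step product) | COc1ccc(cc1)-c1oc2cc(OC)cc3c2c1-c1cc(OC)cc(OC)c1C(O[Si](C)(C)C(C)(C)C)C3 | intermediate
18 | 4,8,10-trimethoxy-1-(4-methoxyphenyl)-6,7-dihydrobenzo[6,7]cyclohepta[1,2,3-cd]benzofuran-7-ol (racemic) | COc1ccc(cc1)-c1oc2cc(OC)cc3c2c1-c1cc(OC)cc(OC)c1C(O)C3 | intermediate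
19 | 4,8,10-trimethoxy-1-(4-methoxyphenyl)benzo[6,7]cyclohepta[1,2,3-cd]benzofuran-7(6H)-one | COc1ccc(cc1)-c1oc2cc(OC)cc3c2c1-c1cc(OC)cc(OC)c1C(=O)C3 | intermediate
20 | 3-bromo-4-methoxybenzonitrile | COc1ccc(C#N)cc1Br | starting material
21 | 4-methoxy-3-[4,8,10-trimethoxy-1-(4-methoxyphenyl)-7-oxo-6,7-dihydrobenzo[6,7]cyclohepta[1,2,3-cd]benzofuran-6-yl]benzonitrile (racemic) | COc1ccc(cc1)-c1oc2cc(OC)cc3c2c1-c1cc(OC)cc(OC)c1C(=O)C3c1cc(C#N)ccc1OC | intermediate
22 | 3-[(6R,7S)-7-hydroxy-4,8,10-trimethoxy-1-(4-methoxyphenyl)-6,7-dihydrobenzo[6,7]cyclohepta[1,2,3-cd]benzofuran-6-yl]-4-methoxybenzonitrile (OH cis to the C6 aryl group) | N#Cc1ccc(OC)c([C@H]2c3cc(OC)cc4oc(-c5ccc(OC)cc5)c(-c5cc(OC)cc(OC)c5[C@H]2O)c34)c1 | intermediate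
23 | anisole | COc1ccccc1 | starting material
24 | 4-methoxy-3-[(6R,7S)-4,8,10-trimethoxy-1,7-bis(4-methoxyphenyl)-6,7-dihydrobenzo[6,7]cyclohepta[1,2,3-cd]benzofuran-6-yl]benzonitrile (C6 and C7 aryl groups trans) | N#Cc1ccc(OC)c([C@H]2c3cc(OC)cc4oc(-c5ccc(OC)cc5)c(-c5cc(OC)cc(OC)c5[C@@H]2c2ccc(OC)cc2)c34)c1 | intermediate
25 | 4-methoxy-3-[(1S,6R,7S,11bS)-4,8,10-trimethoxy-1,7-bis(4-methoxyphenyl)-1,6,7,11b-tetrahydrobenzo[6,7]cyclohepta[1,2,3-cd]benzofuran-6-yl]benzonitrile | N#Cc1ccc(OC)c([C@H]2c3cc(OC)cc4c3[C@H](c3cc(OC)cc(OC)c3[C@@H]2c2ccc(OC)cc2)[C@@H](c2ccc(OC)cc2)O4)c1 | intermediate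
26 | N-(diisobutylalumino)aldimine derived from 25 (same four stereocentres) | CC(C)C[Al](CC(C)C)N=Cc1ccc(OC)c([C@H]2c3cc(OC)cc4c3[C@H](c3cc(OC)cc(OC)c3[C@@H]2c2ccc(OC)cc2)[C@@H](c2ccc(OC)cc2)O4)c1 | intermediate
27 | 4-methoxy-3-[(1S,6R,7S,11bS)-4,8,10-trimethoxy-1,7-bis(4-methoxyphenyl)-1,6,7,11b-tetrahydrobenzo[6,7]cyclohepta[1,2,3-cd]benzofuran-6-yl]benzaldehyde | O=Cc1ccc(OC)c([C@H]2c3cc(OC)cc4c3[C@H](c3cc(OC)cc(OC)c3[C@@H]2c2ccc(OC)cc2)[C@@H](c2ccc(OC)cc2)O4)c1 | intermediate
28 | vitisinol B, 3-[(1S,6R,7S,11bS)-4,8,10-trihydroxy-1,7-bis(4-hydroxyphenyl)-1,6,7,11b-tetrahydrobenzo[6,7]cyclohepta[1,2,3-cd]benzofuran-6-yl]-4-hydroxybenzaldehyde | O=Cc1ccc(O)c([C@H]2c3cc(O)cc4c3[C@H](c3cc(O)cc(O)c3[C@@H]2c2ccc(O)cc2)[C@@H](c2ccc(O)cc2)O4)c1 | target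

**Step count and risks**
Total steps: 18. Longest linear sequence: 17 steps (3 → 28, steps 2–18); the ring-B branch (step 1) joins at step 6.

Steps most likely to fail:

Step 10. The entropically demanding seven-membered C–C closure may lose to intermolecular arylation or hydrodehalogenation, or the sequence may stall after the first bond. The fallback separates the two bond formations and changes both activation modes. It sets out from 15, which is converted (TMSCl, NaI, Et3N, MeCN) into its (Z)-trimethylsilyl enol ether F1. Fluoride-promoted Pd-catalysed intramolecular arylation of the silyl enol ether at the C–I bond (Pd(OAc)2, P(tBu)3, CsF, toluene, 80 °C) then gives the seven-membered bromo ketone 16, now isolated. A copper-catalysed Ullmann-type enolate O-arylation (CuI, 1,10-phenanthroline, Cs2CO3, DMF, 100 °C) closes the furan and the route is rejoined at 17.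

Step 15. The C7 cation may lose the C6 proton to give the cyclic triarylethene, whose re-protonation would erase the C6 configuration; anisole may also attack through its ortho position or with incomplete facial selectivity. The fallback avoids a free cation. It sets out from 22, which is acylated (PivCl, DMAP, pyridine) to the C7 pivalate F2. A stereospecific nickel-catalysed Suzuki–Miyaura coupling of the benzylic pivalate with 2-(4-methoxyphenyl)-5,5-dimethyl-1,3,2-dioxaborinane (Ni(cod)2, SIMes, KOtBu, n-BuOH, THF), run with the carbene ligand that gives inversion at carbon, should convert the cis-pivalate into the trans-diaryl compound, and the route is rejoined at 24.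

Step 16. Protonation of the tetrasubstituted, ring-constrained furan carbon may be slow or occur from the wrong face, and the product may be over-reduced through ionisation of the C1–O2 bond and silane capture. The fallback separates hydrogen delivery from C1 equilibration. It sets out from 24, which is hydrogenated (H2, 50 bar, Pd(OH)2/C, EtOAc, neutral) from the face away from the C6 aryl group to the 1,11b-cis dihydrobenzofuran F3. Treatment with TFA in CH2Cl2 without silane then epimerises C1 through reversible C1–O2 ionisation to the trans isomer, and the route is rejoined at 25.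

Further compounds
F1 | step 10 | (Z)-trimethylsilyl enol ether of 15 | COc1ccc(cc1)/C(O[Si](C)(C)C)=C/c1cc(OC)cc(OC)c1C(O[Si](C)(C)C(C)(C)C)Cc1cc(OC)cc(Br)c1I
F2 | step 15 | (6R,7S)-6-(5-cyano-2-methoxyphenyl)-4,8,10-trimethoxy-1-(4-methoxyphenyl)-6,7-dihydrobenzo[6,7]cyclohepta[1,2,3-cd]benzofuran-7-yl pivalate | N#Cc1ccc(OC)c([C@H]2c3cc(OC)cc4oc(-c5ccc(OC)cc5)c(-c5cc(OC)cc(OC)c5[C@H]2OC(=O)C(C)(C)C)c34)c1
F3 | step 16 | 4-methoxy-3-[(1R,6R,7S,11bS)-4,8,10-trimethoxy-1,7-bis(4-methoxyphenyl)-1,6,7,11b-tetrahydrobenzo[6,7]cyclohepta[1,2,3-cd]benzofuran-6-yl]benzonitrile (1,11b-cis) | N#Cc1ccc(OC)c([C@H]2c3cc(OC)cc4c3[C@H](c3cc(OC)cc(OC)c3[C@@H]2c2ccc(OC)cc2)[C@H](c2ccc(OC)cc2)O4)c1
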